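The route rests on cutting C8–C8a and C6–C7, so that ring A is built around the 1,1-dimethylallyl group instead of being alkylated. Ring A carries oxygen on C8a, C7 and C5, the quaternary side chain on C8 and hydrogen on C6 and C4a, which is the pattern a vinylketene and an ynol ether deliver. One thermal operation joins 3-ethoxycyclobutenone (C8a, C4a, C5, C6) to a triisopropylsiloxyalkyne carrying the side chain (C8, C7), closes ring A and leaves three differently masked oxygens, of which only the future O1 is free. Directed lithiation at C4a, acylation, aroylation and acid closure then add ring C.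

Key step: step 2

Assumption: ethyl 2,2-dimethylbut-3-enoate and 3-ethoxycyclobut-2-en-1-one are bought. Flavone numbering is used for the ring atoms throughout. The target has no stereocentre, and the two stereocentres that arise on the way (cyclobutenone of step 2, diketone of step 6) are racemic and are erased.

Step 1
Reactants: 1 ethyl 2,2-dimethylbut-3-enoate; 2 dibromomethane; 3 triisopropylsilyl trifluoromethanesulfonate
Product: 6 triisopropyl[(3,3-dimethylpent-4-en-1-yn-1-yl)oxy]silane, via lithium dibromoenolate 4 (not isolated), via lithium ynolate 5 (not isolated)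
Conditions: 2, lithium 2,2,6,6-tetramethylpiperidide, THF, −78 °C; 1; n-BuLi, −78 °C to rt; 3, −78 to 0 °C
Reagents that add atoms: dibromomethane 2, BrCBr; triisopropylsilyl trifluoromethanesulfonate 3, CC(C)[Si](C(C)C)(C(C)C)OS(=O)(=O)C(F)(F)F
Why: Kowalski ester homologation halted at the ynolate: LiCHBr2 adds to the non-enolisable ester, bromine–lithium exchange on enolate 4 triggers the carbenoid 1,2-shift of the tert-alkyl group to give 5 (the carbon of 2 becomes C8, the ester carbon C7), and the bulky silyl triflate should trap 5 on oxygen rather than on carbon.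

Step 2
Reactants: 6 triisopropyl[(3,3-dimethylpent-4-en-1-yn-1-yl)oxy]silane; 7 3-ethoxycyclobut-2-en-1-one
Product: 12 5-ethoxy-2-(2-methylbut-3-en-2-yl)-3-[(triisopropylsilyl)oxy]phenol, via vinylketene 8 (not isolated), via vinylcyclobutenone 9 (not isolated), via dienylketene 10 (not isolated), via cyclohexadienone 11 (not isolated)
Conditions: 6 (1.5 equiv), toluene, 110 °C, 7 added slowly by syringe pump; then 135 °C, sealed vessel, argon
Reagents that add atoms: none
Why: Proposed new method: heat should open 7 by four-electron electrocyclic cleavage of its C1–C4 bond to (1-ethoxyvinyl)ketene 8, and the side-chain-bearing alkyne carbon of 6, made nucleophilic by the siloxy oxygen, should attack the central ketene carbon in a [2+2] cycloaddition that forms C8–C8a and C6–C7 and gives racemic 4-vinylcyclobutenone 9. A second, reversible four-electron opening cuts the old C8a–C6 bond and gives dienylketene 10, of which only the isomer holding the ketene and the ethoxyvinyl group cis on the central double bond can go on, so the equilibrium drains through it. Ring A closes by a thermally allowed disrotatory six-electron electrocyclisation that rejoins C4a to C8a, and dienone 11 tautomerises irreversibly to phenol 12, which erases the only stereocentre of the cascade, so that no stereocontrol is needed. The closest known reaction type is the Danheiser benzannulation of alkyl- or aryl-substituted cyclobutenones with triisopropylsiloxyalkynes that carry unbranched alkyl groups, and what is new is the pairing of a 3-alkoxycyclobutenone with a tert-alkyl-substituted siloxyalkyne. The selectivity required is the orientation of the [2+2] step, and the polarisation of the ynol ether secures it, so that the free hydroxyl ends on C8a beside C8 while O7 keeps silicon and O5 keeps ethyl. Slow addition of 7 to an excess of 6 keeps the ketene dilute, which should hold back its self-condensation and the acylation of the hindered phenol, and the neutral medium leaves the vinyl group and the silyl ether alone.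

Step 3
Reactants: 12 5-ethoxy-2-(2-methylbut-3-en-2-yl)-3-[(triisopropylsilyl)oxy]phenol
Product: 13 [5-ethoxy-3-(methoxymethoxy)-2-(2-methylbut-3-en-2-yl)phenoxy]triisopropylsilane
Conditions: NaH, MOMCl, THF–DMF, 0 °C to rt
Reagents that add atoms: chloromethyl methyl ether, COCCl
Why: Williamson-type O-alkylation of the sodium phenoxide, in which O8a is the only free hydroxyl, the hindered triisopropylsilyl group should not migrate, and the acetal installed serves both as mask of the future O1 and as directing group for step 5.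

Step 4
Reactants: 14 (benzyloxy)acetyl chloride; 15 N,O-dimethylhydroxylamine hydrochloride
Product: 16 2-(benzyloxy)-N-methoxy-N-methylacetamide
Conditions: Et3N (2.2 equiv), CH2Cl2, 0 °C to rt
Reagents that add atoms: none
Why: Schotten–Baumann-type N-acylation of the liberated hydroxylamine by an acid chloride, a routine Weinreb amide preparation.

Step 5
Reactants: 13 [5-ethoxy-3-(methoxymethoxy)-2-(2-methylbut-3-en-2-yl)phenoxy]triisopropylsilane; 16 2-(benzyloxy)-N-methoxy-N-methylacetamide
Product: 18 2-(benzyloxy)-1-{6-ethoxy-2-(methoxymethoxy)-3-(2-methylbut-3-en-2-yl)-4-[(triisopropylsilyl)oxy]phenyl}ethan-1-one, via aryllithium 17 (not isolated)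
Conditions: n-BuLi, TMEDA, THF, 0 °C; 16, −78 to 0 °C; aq. NH4Cl
Reagents that add atoms: none
Why: Directed ortho-metalation followed by Weinreb ketone synthesis: C4a–H is the only position flanked by two coordinating ether oxygens (acetal on C8a, ethoxy on C5), whereas C6–H lies beside the bulky and poorly coordinating siloxy group, and the chelated tetrahedral adduct stops the addition at the ketone.

Step 6
Reactants: 18 2-(benzyloxy)-1-{6-ethoxy-2-(methoxymethoxy)-3-(2-methylbut-3-en-2-yl)-4-[(triisopropylsilyl)oxy]phenyl}ethan-1-one; 19 4-methoxybenzoyl chloride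
Product: 21 2-(benzyloxy)-1-{6-ethoxy-2-(methoxymethoxy)-3-(2-methylbut-3-en-2-yl)-4-[(triisopropylsilyl)oxy]phenyl}-3-(4-methoxyphenyl)propane-1,3-dione (racemic), via lithium enolate 20 (not isolated)
Conditions: LiN(SiMe3)2 (2.2 equiv), THF, −78 °C; 19, −78 to 0 °C; aq. NH4Cl
Reagents that add atoms: none
Why: Crossed Claisen-type C-acylation of a lithium enolate by an aroyl chloride, driven to the carbon-acylated product because the second equivalent of base turns the more acidic 1,3-diketone into its enolate; the new stereocentre (future C3) is formed racemic, is configurationally labile and disappears in step 7.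

Step 7
Reactants: 21 2-(benzyloxy)-1-{6-ethoxy-2-(methoxymethoxy)-3-(2-methylbut-3-en-2-yl)-4-[(triisopropylsilyl)oxy]phenyl}-3-(4-methoxyphenyl)propane-1,3-dione
Product: 23 3-(benzyloxy)-5-ethoxy-2-(4-methoxyphenyl)-8-(2-methylbut-3-en-2-yl)-7-[(triisopropylsilyl)oxy]-4H-chromen-4-one, via phenolic diketone 22 (not isolated)
Conditions: HCl (dilute), MeOH–THF, 50 °C
Reagents that add atoms: none
Why: Acid-catalysed acetal cleavage followed by the cyclodehydration that ends a Baker–Venkataraman flavone synthesis; only O8a is unmasked, so only the 8-substituted chromone can form, while the phenolic silyl ether, the benzyl and ethyl ethers and the monosubstituted alkene should tolerate dilute acid.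

Step 8
Reactants: 23 3-(benzyloxy)-5-ethoxy-2-(4-methoxyphenyl)-8-(2-methylbut-3-en-2-yl)-7-[(triisopropylsilyl)oxy]-4H-chromen-4-one
Product: 24 3,5-dihydroxy-2-(4-methoxyphenyl)-8-(2-methylbut-3-en-2-yl)-7-[(triisopropylsilyl)oxy]-4H-chromen-4-one
Conditions: BCl3 (4 equiv), pentamethylbenzene (3 equiv), CH2Cl2, −78 to 0 °C; then H2O
Reagents that add atoms: none
Why: Chelation-directed Lewis acid dealkylation: BCl3 bound to the C4 carbonyl should cleave only the two ethers that can close a boron chelate with it (benzyl on O3, ethyl on O5) and spare the remote 4'-methyl ether, pentamethylbenzene takes up the benzyl cation, and because O7 is still silylated and O1 sits in ring C no hydroxyl group flanks the side chain and could add to the monosubstituted alkene under the liberated HCl.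

Step 9
Reactants: 24 3,5-dihydroxy-2-(4-methoxyphenyl)-8-(2-methylbut-3-en-2-yl)-7-[(triisopropylsilyl)oxy]-4H-chromen-4-one
Product: 25 3,5,7-trihydroxy-2-(4-methoxyphenyl)-8-(2-methylbut-3-en-2-yl)-4H-chromen-4-one
Conditions: Bu4NF, AcOH, THF, 0 °C
Reagents that add atoms: none
Why: Fluoride-driven cleavage of a phenolic silyl ether, with acetic acid as buffer so that the acidic flavonol does not remain as an oxidation-prone polyanion, and with nothing else in 24 that reacts with fluoride.

Compound list
1 | ethyl 2,2-dimethylbut-3-enoate | CCOC(=O)C(C)(C)C=C | starting material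
2 | dibromomethane | BrCBr | starting material
3 | triisopropylsilyl trifluoromethanesulfonate | CC(C)[Si](C(C)C)(C(C)C)OS(=O)(=O)C(F)(F)F | starting material
4 | lithium 1,1-dibromo-3,3-dimethylpenta-1,4-dien-2-olate | C=CC(C)(C)C([O-])=C(Br)Br.[Li+] | intermediate
5 | lithium 3,3-dimethylpent-4-en-1-yn-1-olate | C=CC(C)(C)C#C[O-].[Li+] | intermediate
6 | triisopropyl[(3,3-dimethylpent-4-en-1-yn-1-yl)oxy]silane | C=CC(C)(C)C#CO[Si](C(C)C)(C(C)C)C(C)C | intermediate
7 | 3-ethoxycyclobut-2-en-1-one | CCOC1=CC(=O)C1 | starting material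
8 | 3-ethoxybuta-1,3-dien-1-one, the (1-ethoxyvinyl)ketene | C=C(OCC)C=C=O | intermediate
9 | 4-(1-ethoxyvinyl)-2-(2-methylbut-3-en-2-yl)-3-[(triisopropylsilyl)oxy]cyclobut-2-en-1-one (racemic) | C=CC(C)(C)C1=C(O[Si](C(C)C)(C(C)C)C(C)C)C(C(=C)OCC)C1=O | intermediate
10 | (3E)-5-ethoxy-2-(2-methylbut-3-en-2-yl)-3-[(triisopropylsilyl)oxy]hexa-1,3,5-trien-1-one (ketene and ethoxyvinyl cis) | C=CC(C)(C)C(=C=O)/C(O[Si](C(C)C)(C(C)C)C(C)C)=C\C(=C)OCC | intermediate
11 | 5-ethoxy-2-(2-methylbut-3-en-2-yl)-3-[(triisopropylsilyl)oxy]cyclohexa-2,4-dien-1-one | C=CC(C)(C)C1=C(O[Si](C(C)C)(C(C)C)C(C)C)C=C(OCC)CC1=O | intermediate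
12 | 5-ethoxy-2-(2-methylbut-3-en-2-yl)-3-[(triisopropylsilyl)oxy]phenol | C=CC(C)(C)c1c(O)cc(OCC)cc1O[Si](C(C)C)(C(C)C)C(C)C | intermediate
13 | [5-ethoxy-3-(methoxymethoxy)-2-(2-methylbut-3-en-2-yl)phenoxy]triisopropylsilane | C=CC(C)(C)c1c(OCOC)cc(OCC)cc1O[Si](C(C)C)(C(C)C)C(C)C | intermediate
14 | (benzyloxy)acetyl chloride | O=C(Cl)COCc1ccccc1 | starting material
15 | N,O-dimethylhydroxylamine hydrochloride | CNOC.Cl | starting material
16 | 2-(benzyloxy)-N-methoxy-N-methylacetamide | CON(C)C(=O)COCc1ccccc1 | intermediate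
17 | {6-ethoxy-2-(methoxymethoxy)-3-(2-methylbut-3-en-2-yl)-4-[(triisopropylsilyl)oxy]phenyl}lithium | [Li]c1c(OCC)cc(O[Si](C(C)C)(C(C)C)C(C)C)c(C(C)(C)C=C)c1OCOC | intermediate
18 | 2-(benzyloxy)-1-{6-ethoxy-2-(methoxymethoxy)-3-(2-methylbut-3-en-2-yl)-4-[(triisopropylsilyl)oxy]phenyl}ethan-1-one | C=CC(C)(C)c1c(OCOC)c(C(=O)COCc2ccccc2)c(OCC)cc1O[Si](C(C)C)(C(C)C)C(C)C | intermediate
19 | 4-methoxybenzoyl chloride | COc1ccc(cc1)C(Cl)=O | starting material
20 | lithium (Z)-enolate of 18 (oxide and benzyloxy cis, chelated) | C=CC(C)(C)c1c(OCOC)c(/C([O-])=C/OCc2ccccc2)c(OCC)cc1O[Si](C(C)C)(C(C)C)C(C)C.[Li+] | intermediate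
21 | 2-(benzyloxy)-1-{6-ethoxy-2-(methoxymethoxy)-3-(2-methylbut-3-en-2-yl)-4-[(triisopropylsilyl)oxy]phenyl}-3-(4-methoxyphenyl)propane-1,3-dione (racemic, keto–enol mixture) | C=CC(C)(C)c1c(OCOC)c(C(=O)C(OCc2ccccc2)C(=O)c2ccc(OC)cc2)c(OCC)cc1O[Si](C(C)C)(C(C)C)C(C)C | intermediate
22 | 2-(benzyloxy)-1-{6-ethoxy-2-hydroxy-3-(2-methylbut-3-en-2-yl)-4-[(triisopropylsilyl)oxy]phenyl}-3-(4-methoxyphenyl)propane-1,3-dione (racemic) | C=CC(C)(C)c1c(O)c(C(=O)C(OCc2ccccc2)C(=O)c2ccc(OC)cc2)c(OCC)cc1O[Si](C(C)C)(C(C)C)C(C)C | intermediate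
23 | 3-(benzyloxy)-5-ethoxy-2-(4-methoxyphenyl)-8-(2-methylbut-3-en-2-yl)-7-[(triisopropylsilyl)oxy]-4H-chromen-4-one | C=CC(C)(C)c1c(O[Si](C(C)C)(C(C)C)C(C)C)cc(OCC)c2c(=O)c(OCc3ccccc3)c(-c3ccc(OC)cc3)oc12 | intermediate
24 | 3,5-dihydroxy-2-(4-methoxyphenyl)-8-(2-methylbut-3-en-2-yl)-7-[(triisopropylsilyl)oxy]-4H-chromen-4-one | C=CC(C)(C)c1c(O[Si](C(C)C)(C(C)C)C(C)C)cc(O)c2c(=O)c(O)c(-c3ccc(OC)cc3)oc12 | intermediate
25 | 3,5,7-trihydroxy-2-(4-methoxyphenyl)-8-(2-methylbut-3-en-2-yl)-4H-chromen-4-one | C=CC(C)(C)c1c(O)cc(O)c2c(=O)c(O)c(-c3ccc(OC)cc3)oc12 | target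

Total step count: 9. Longest linear sequence: 8 steps (1, 2, 3, 5, 6, 7, 8, 9); step 4 is a one-step side branch.

Steps most likely to fail

**Step 2 (the labelled step).**
- The addition of the hindered alkyne carbon to the ketene may be slower than self-condensation of the vinylketene.
- The vinylogous ester may need a ring-opening temperature at which the ynol silyl ether isomerises by silyl shift.
- The phenol formed may be acylated by further ketene.

The fallback uses known chemistry only. It sets out from Weinreb amide 16 and comes back to the route at target 25. Ring A is taken ready-made, and the bond from C8 to the side chain is made by aromatic Claisen rearrangement. Purchased phloroglucinol is protected (NaH, MOMCl) as 1,3,5-tris(methoxymethoxy)benzene F1. This is lithiated (n-BuLi) and acylated with 16 to give 2-(benzyloxy)-1-[2,4,6-tris(methoxymethoxy)phenyl]ethan-1-one F2. Aroylation with LiN(SiMe3)2 and 19 as in step 6 gives 2-(benzyloxy)-1-(4-methoxyphenyl)-3-[2,4,6-tris(methoxymethoxy)phenyl]propane-1,3-dione F3. HCl in MeOH as in step 7 then gives 3-(benzyloxy)-5,7-dihydroxy-2-(4-methoxyphenyl)-4H-chromen-4-one F4; the two ortho oxygens are equivalent here, so no regiochemical question arises. K2CO3 and prenyl bromide in acetone alkylate the only non-chelated hydroxyl to give 3-(benzyloxy)-5-hydroxy-2-(4-methoxyphenyl)-7-[(3-methylbut-2-en-1-yl)oxy]-4H-chromen-4-one F5. Heating in N,N-diethylaniline at about 190 °C moves the allyl unit with inversion to C8 and gives 3-(benzyloxy)-5,7-dihydroxy-2-(4-methoxyphenyl)-8-(2-methylbut-3-en-2-yl)-4H-chromen-4-one F6, which has to be separated from the product of migration to C6. BCl3 with pentamethylbenzene at −78 °C then removes the benzyl group and gives 25.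

**Step 1.** Addition of LiCHBr2 to the carbonyl group beside the quaternary carbon may be slower than decay of the carbenoid, and silylation may partly occur on carbon.

The fallback sets out from ester 1 and comes back at ynolate 5. It reaches the ynolate by oxidation of an acetylide instead of by rearrangement. i-Bu2AlH in CH2Cl2 at −78 °C reduces 1 to 2,2-dimethylbut-3-enal F7. Ohira–Bestmann homologation (dimethyl (1-diazo-2-oxopropyl)phosphonate, K2CO3, MeOH) gives 3,3-dimethylpent-1-en-4-yne F8, which is handled in solution because of its volatility. n-BuLi in THF gives (3,3-dimethylpent-4-en-1-yn-1-yl)lithium F9, and lithium tert-butyl peroxide (LiOOt-Bu, from t-BuOOH and LiN(SiMe3)2) transfers oxygen to it and gives 5. This is silylated with 3 as in step 1.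

**Step 6.** Acylation may take place on the enolate oxygen or twice instead of once on carbon, and the crowded enolate may react sluggishly, so that the base consumes the acid chloride.

The fallback sets out from ketone 18 and comes back at phenolic diketone 22. It replaces the intermolecular acylation by the intramolecular acyl transfer of the Baker–Venkataraman rearrangement. Dilute HCl in MeOH removes the acetal and gives 2-(benzyloxy)-1-{6-ethoxy-2-hydroxy-3-(2-methylbut-3-en-2-yl)-4-[(triisopropylsilyl)oxy]phenyl}ethan-1-one F10. Treatment with 19, Et3N and DMAP in CH2Cl2 gives 2-[(benzyloxy)acetyl]-3-ethoxy-6-(2-methylbut-3-en-2-yl)-5-[(triisopropylsilyl)oxy]phenyl 4-methoxybenzoate F11. KOt-Bu in THF at 0 °C moves the aroyl group from oxygen to the enolate carbon through a six-membered transition state and gives 22, which closes to 23 under the acid of step 7.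

Further compounds
F1 | step 2 | 1,3,5-tris(methoxymethoxy)benzene | COCOc1cc(OCOC)cc(OCOC)c1
F2 | step 2 | 2-(benzyloxy)-1-[2,4,6-tris(methoxymethoxy)phenyl]ethan-1-one | COCOc1cc(OCOC)c(C(=O)COCc2ccccc2)c(OCOC)c1
F3 | step 2 | 2-(benzyloxy)-1-(4-methoxyphenyl)-3-[2,4,6-tris(methoxymethoxy)phenyl]propane-1,3-dione (racemic) | COCOc1cc(OCOC)c(C(=O)C(OCc2ccccc2)C(=O)c2ccc(OC)cc2)c(OCOC)c1
F4 | step 2 | 3-(benzyloxy)-5,7-dihydroxy-2-(4-methoxyphenyl)-4H-chromen-4-one | COc1ccc(cc1)-c1oc2cc(O)cc(O)c2c(=O)c1OCc1ccccc1
F5 | step 2 | 3-(benzyloxy)-5-hydroxy-2-(4-methoxyphenyl)-7-[(3-methylbut-2-en-1-yl)oxy]-4H-chromen-4-one | COc1ccc(cc1)-c1oc2cc(OCC=C(C)C)cc(O)c2c(=O)c1OCc1ccccc1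
F6 | step 2 | 3-(benzyloxy)-5,7-dihydroxy-2-(4-methoxyphenyl)-8-(2-methylbut-3-en-2-yl)-4H-chromen-4-one | C=CC(C)(C)c1c(O)cc(O)c2c(=O)c(OCc3ccccc3)c(-c3ccc(OC)cc3)oc12
F7 | step 1 | 2,2-dimethylbut-3-enal | C=CC(C)(C)C=O
F8 | step 1 | 3,3-dimethylpent-1-en-4-yne | C=CC(C)(C)C#C
F9 | step 1 | (3,3-dimethylpent-4-en-1-yn-1-yl)lithium | [Li]C#CC(C)(C)C=C
F10 | step 6 | 2-(benzyloxy)-1-{6-ethoxy-2-hydroxy-3-(2-methylbut-3-en-2-yl)-4-[(triisopropylsilyl)oxy]phenyl}ethan-1-one | C=CC(C)(C)c1c(O)c(C(=O)COCc2ccccc2)c(OCC)cc1O[Si](C(C)C)(C(C)C)C(C)C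
F11 | step 6 | 2-[(benzyloxy)acetyl]-3-ethoxy-6-(2-methylbut-3-en-2-yl)-5-[(triisopropylsilyl)oxy]phenyl 4-methoxybenzoate | C=CC(C)(C)c1c(OC(=O)c2ccc(OC)cc2)c(C(=O)COCc2ccccc2)c(OCC)cc1O[Si](C(C)C)(C(C)C)C(C)C
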